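Each hexasubstituted benzene ring is divided into a two-carbon unit (C1, bearing the CH2–N arm, and its brominated neighbour C2) and a symmetric four-carbon unit (C3–C6, carrying Br, OMe, OMe, Br). A twofold Diels–Alder reaction of a bis(bromoalkyne) urea with 2,5-dibromo-3,4-dimethoxythiophene 1,1-dioxide, with loss of SO2 from each adduct, forms the C2–C3 and C6–C1 bonds of both rings and delivers both fully substituted arenes in one operation, every substituent being placed by connectivity and not by aromatic substitution. The precursor is the linear, achiral N,N'-bis(3-bromoprop-2-yn-1-yl)urea; global O-demethylation then gives the bis(catechol) target.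

Key step: step 5

Remark: the target has no stereocentre and is achiral, so there is no enantiomer to select and the route needs no stereocontrol. Ring numbering used below: C1 carries CH2N; C2, C3 and C6 carry Br; C4 and C5 carry O.

Step 1
Reactants: 1 propargylamine; 2 1,1'-carbonyldiimidazole
Product: 4 N,N'-di(prop-2-yn-1-yl)urea, via carbamoylimidazole 3 (not isolated)
Conditions: 2 (1.0 equiv), 1 (2.1 equiv), THF, 0 °C → rt → 50 °C
Reagents that add atoms: none
Why: Acyl transfer from CDI to the primary amine gives the carbamoylimidazole, which a second equivalent of amine attacks with loss of imidazole (CDI urea synthesis); no stereocentre is formed.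

Step 2
Reactants: 4 N,N'-di(prop-2-yn-1-yl)urea
Product: 6 N,N'-bis(3-bromoprop-2-yn-1-yl)urea, via mono-bromoalkyne urea 5 (not isolated)
Conditions: NBS (2.3 equiv), AgNO3 (10 mol%), acetone (DMF co-solvent if needed), rt, dark
Reagents that add atoms: N-bromosuccinimide, O=C1CCC(=O)N1Br
Why: Silver(I) activates the terminal alkyne C–H as a silver acetylide that NBS brominates (silver-catalysed bromination of terminal alkynes), a reaction that tolerates N–H amides and carbamates and should leave the urea untouched at room temperature.

Step 3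
Reactants: 7 3,4-dimethoxythiophene
Product: 9 2,5-dibromo-3,4-dimethoxythiophene, via 2-bromo-3,4-dimethoxythiophene 8 (not isolated)
Conditions: NBS (2.05 equiv), DMF, 0 °C, dark; used without storage
Reagents that add atoms: N-bromosuccinimide, O=C1CCC(=O)N1Br
Why: Electrophilic aromatic bromination takes place at the two α-positions, the only ring C–H positions of the electron-rich thiophene.

Step 4
Reactants: 9 2,5-dibromo-3,4-dimethoxythiophene
Product: 11 2,5-dibromo-3,4-dimethoxythiophene 1,1-dioxide, via thiophene S-oxide 10 (not isolated)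
Conditions: dimethyldioxirane (ca. 0.07 M in acetone, 3 equiv), CH2Cl2, −20 °C → rt; evaporation
Reagents that add atoms: dimethyldioxirane, CC1(C)OO1
Why: Electrophilic oxygen transfer from the dioxirane to sulfur runs through the S-oxide to the sulfone under neutral conditions (dioxirane oxidation of thiophenes to 1,1-dioxides), and the two α-bromines shield S-oxide and sulfone from [4+2] self-dimerisation.

Step 5
Reactants: 6 N,N'-bis(3-bromoprop-2-yn-1-yl)urea; 11 2,5-dibromo-3,4-dimethoxythiophene 1,1-dioxide
Product: 15 N,N'-bis(2,3,6-tribromo-4,5-dimethoxybenzyl)urea, via bridged mono-adduct 12 (not isolated), via mono-arene bromoalkyne 13 (not isolated), via bridged second adduct 14 (not isolated)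
Conditions: 11 (3 equiv), BHT (5 mol%), 1,2-dichlorobenzene, 120 °C, slow N2 sweep
Reagents that add atoms: none
Why: The sulfone 11 is a non-aromatic cyclic diene whose C2–C5 unit adds thermally across each bromoalkyne of 6 in a concerted [4+2] cycloaddition, its sulfone-lowered LUMO pairing with the bromine-raised alkyne HOMO, to give a 7-thiabicyclo[2.2.1]hepta-2,5-diene 7,7-dioxide (12, then 14) that loses SO2 by cheletropic extrusion and aromatises irreversibly. The closest known reaction type is the benzannulation of halogenated thiophene 1,1-dioxides with alkynes (Diels–Alder reaction followed by SO2 extrusion). Each of the two benzene rings is closed by intermolecular [4+2] cycloaddition, which forms the C2–C3 and C6–C1 bonds, followed by retro-cheletropic aromatisation. No stereocentre is created in the product, since the bridgehead centres of the racemic adducts are erased when SO2 leaves. Regiochemistry cannot go wrong because the diene is C2v-symmetric and both orientations of the alkyne give the same arene, with CH2N at C1, Br at C2, C3 and C6 and OMe at C4 and C5. The step needs cycloaddition to outrun self-dimerisation of the sulfone and decomposition of the bromoalkyne, which the dimer-blocking 2,5-dibromo substitution, the excess of 11, the radical inhibitor and the metal- and base-free medium (in which the urea N–H groups are inert) should secure.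

Step 6
Reactants: 15 N,N'-bis(2,3,6-tribromo-4,5-dimethoxybenzyl)urea
Product: 17 N,N'-bis(2,3,6-tribromo-4,5-dihydroxybenzyl)urea, via bis(bromodioxaborole) urea 16 (not isolated)
Conditions: BBr3 (1 M in CH2Cl2, 8 equiv), CH2Cl2, −78 °C → rt; then H2O, 0 °C
Reagents that add atoms: none
Why: Each aryl methyl ether complexes BBr3 and loses its methyl group by bromide attack (BBr3 ether cleavage), the cyclic aryl borates hydrolyse on work-up, and the aryl bromides, the urea and the benzylic C–N bonds on the electron-poor rings should survive.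

Compound list
1 | propargylamine (prop-2-yn-1-amine) | C#CCN | starting material
2 | 1,1'-carbonyldiimidazole (CDI) | O=C(n1ccnc1)n1ccnc1 | starting material
3 | N-(prop-2-yn-1-yl)-1H-imidazole-1-carboxamide (forms in step 1, not isolated) | C#CCNC(=O)n1ccnc1 | intermediate
4 | N,N'-di(prop-2-yn-1-yl)urea | O=C(NCC#C)NCC#C | intermediate
5 | N-(3-bromoprop-2-yn-1-yl)-N'-(prop-2-yn-1-yl)urea (forms in step 2, not isolated) | O=C(NCC#C)NCC#CBr | intermediate
6 | N,N'-bis(3-bromoprop-2-yn-1-yl)urea | O=C(NCC#CBr)NCC#CBr | intermediate
7 | 3,4-dimethoxythiophene | COc1cscc1OC | starting material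
8 | 2-bromo-3,4-dimethoxythiophene (forms in step 3, not isolated) | COc1csc(Br)c1OC | intermediate
9 | 2,5-dibromo-3,4-dimethoxythiophene | COc1c(Br)sc(Br)c1OC | intermediate
10 | 2,5-dibromo-3,4-dimethoxythiophene 1-oxide (forms in step 4, not isolated) | COC1=C(Br)S(=O)C(Br)=C1OC | intermediate
11 | 2,5-dibromo-3,4-dimethoxythiophene 1,1-dioxide | COC1=C(Br)S(=O)(=O)C(Br)=C1OC | intermediate
12 | N-(3-bromoprop-2-yn-1-yl)-N'-[(1,3,4-tribromo-5,6-dimethoxy-7,7-dioxo-7-thiabicyclo[2.2.1]hepta-2,5-dien-2-yl)methyl]urea (racemic, the bicycle fixes the relative configuration of the two bridgeheads; forms in step 5, not isolated) | O=C(NCC#CBr)NCC1=C(Br)C2(Br)C(OC)=C(OC)C1(Br)S2(=O)=O | intermediate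
13 | N-(3-bromoprop-2-yn-1-yl)-N'-(2,3,6-tribromo-4,5-dimethoxybenzyl)urea (forms in step 5, not isolated) | O=C(NCC#CBr)NCc1c(Br)c(OC)c(OC)c(Br)c1Br | intermediate
14 | N-(2,3,6-tribromo-4,5-dimethoxybenzyl)-N'-[(1,3,4-tribromo-5,6-dimethoxy-7,7-dioxo-7-thiabicyclo[2.2.1]hepta-2,5-dien-2-yl)methyl]urea (racemic; forms in step 5, not isolated) | O=C(NCc1c(Br)c(OC)c(OC)c(Br)c1Br)NCC1=C(Br)C2(Br)C(OC)=C(OC)C1(Br)S2(=O)=O | intermediate
15 | N,N'-bis(2,3,6-tribromo-4,5-dimethoxybenzyl)urea | O=C(NCc1c(Br)c(OC)c(OC)c(Br)c1Br)NCc1c(Br)c(OC)c(OC)c(Br)c1Br | intermediate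
16 | N,N'-bis[(2,4,6,7-tetrabromo-1,3,2-benzodioxaborol-5-yl)methyl]urea (forms in step 6, hydrolysed on work-up, not isolated) | O=C(NCc1c(Br)c2OB(Br)Oc2c(Br)c1Br)NCc1c(Br)c2OB(Br)Oc2c(Br)c1Br | intermediate
17 | N,N'-bis(2,3,6-tribromo-4,5-dihydroxybenzyl)urea (achiral) | O=C(NCc1c(Br)c(O)c(O)c(Br)c1Br)NCc1c(Br)c(O)c(O)c(Br)c1Br | target

Total step count: 6. Longest linear sequence: 4 steps (steps 1, 2, 5, 6 or steps 3, 4, 5, 6).

Steps most likely to fail

Step 5. The cycloaddition may be too slow at temperatures the partners tolerate, so that thermal decay or self-dimerisation of the sulfone and oligomerisation of the bromoalkyne take over, or the reaction may stall after the first ring. The fallback gives up the cycloaddition and builds the arene by substitution chemistry; it sets out from CDI 2 and returns at 15. Commercial 3,4-dimethoxytoluene F1 would be brominated at all three free ring positions (Br2 in excess, Fe cat., CH2Cl2) to 2,3,6-tribromo-4,5-dimethoxytoluene F2. Wohl–Ziegler bromination (NBS, AIBN, PhCF3, reflux) should give 2,3,6-tribromo-4,5-dimethoxybenzyl bromide F3. Azide displacement (NaN3, DMF, rt) should give 2,3,6-tribromo-4,5-dimethoxybenzyl azide F4, and Staudinger reduction (PPh3, THF/H2O) should give 2,3,6-tribromo-4,5-dimethoxybenzylamine F5. Two equivalents of the amine would then be coupled with 2 (THF, 50 °C) to give 15.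

Step 4. Oxygen transfer may go to the electron-rich ring carbons instead of sulfur, or stop at the S-oxide, which would then be consumed by dimerisation; the enol ether units of the sulfone may also hydrolyse during isolation. The fallback oxidises before it halogenates; it sets out from 7 and returns at 11. Double α-lithiation and silylation (n-BuLi, TMEDA, THF, −78 → 0 °C; TMSCl) should give 3,4-dimethoxy-2,5-bis(trimethylsilyl)thiophene F6, whose silyl groups make sulfur more nucleophilic and block dimerisation. Oxidation with mCPBA (CH2Cl2, rt) should give 3,4-dimethoxy-2,5-bis(trimethylsilyl)thiophene 1,1-dioxide F7, and ipso-bromodesilylation (Br2, AgBF4, CH2Cl2, 0 °C) should deliver 11.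

Step 2. Silver(I) may trigger cyclisation of the urea oxygen or nitrogen onto the activated alkyne, or NBS may N-brominate the urea, so that the bis(bromoalkyne) is eroded. The fallback installs the bromoalkyne before the urea exists; it sets out from 1 and returns at 6. Protection (Boc2O, CH2Cl2, rt) should give tert-butyl prop-2-yn-1-ylcarbamate F8, and silver-catalysed bromination (NBS, AgNO3 cat., acetone, rt) should give tert-butyl (3-bromoprop-2-yn-1-yl)carbamate F9. Acidolysis (HCl, 1,4-dioxane, rt) should give 3-bromoprop-2-yn-1-amine hydrochloride F10. Two equivalents of the salt would be coupled with 2 (Et3N, CH2Cl2, 0 °C → rt) to give 6.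

Further compounds
F1 | step 5 | 3,4-dimethoxytoluene | Cc1ccc(OC)c(OC)c1
F2 | step 5 | 2,3,6-tribromo-4,5-dimethoxytoluene (1,2,4-tribromo-5,6-dimethoxy-3-methylbenzene) | Cc1c(Br)c(OC)c(OC)c(Br)c1Br
F3 | step 5 | 2,3,6-tribromo-4,5-dimethoxybenzyl bromide | BrCc1c(Br)c(OC)c(OC)c(Br)c1Br
F4 | step 5 | 2,3,6-tribromo-4,5-dimethoxybenzyl azide | [N-]=[N+]=NCc1c(Br)c(OC)c(OC)c(Br)c1Br
F5 | step 5 | 2,3,6-tribromo-4,5-dimethoxybenzylamine | NCc1c(Br)c(OC)c(OC)c(Br)c1Br
F6 | step 4 | 3,4-dimethoxy-2,5-bis(trimethylsilyl)thiophene | COc1c([Si](C)(C)C)sc([Si](C)(C)C)c1OC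
F7 | step 4 | 3,4-dimethoxy-2,5-bis(trimethylsilyl)thiophene 1,1-dioxide | COC1=C([Si](C)(C)C)S(=O)(=O)C([Si](C)(C)C)=C1OC
F8 | step 2 | tert-butyl prop-2-yn-1-ylcarbamate | C#CCNC(=O)OC(C)(C)C
F9 | step 2 | tert-butyl (3-bromoprop-2-yn-1-yl)carbamate | BrC#CCNC(=O)OC(C)(C)C
F10 | step 2 | 3-bromoprop-2-yn-1-amine hydrochloride | Cl.NCC#CBr
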